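## Retrosynthetic overview

1. The hydroxy-methoxy-quinone is unveiled last from aryl tosylate 27 (cerium oxidation, then displacement of the tosyloxy group that marks the future quinone OH); the C8 methyl comes from a C8 ketone via enol triflate, cuprate and OH-directed hydrogenation.
2. Key disconnection C9–C11: intermolecular aldol addition of the C9 enolate of bicyclic enone 13 to aryl aldehyde 18, followed by benzylic deoxygenation, joins arene and decalin and creates the quaternary C9.
3. The cis-decalin 11 (5-OH and 10-H syn) comes from the achiral p-quinol dienone 6 by a catalytic enantioselective intramolecular Michael addition of a tethered bis-sulfonyl carbanion, then desulfonylation.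
4. Dienone 6 comes from phenol, prenyl bromide and bis(phenylsulfonyl)methane; aldehyde 18 comes from 1,2,4,5-tetramethoxybenzene.
5. Ring order: ring B (the former phenol ring) first, ring A closed onto it (C1–C10 bond), the pre-formed arene oxidised to the quinone at the end.

Convention: decalin carbons carry terpenoid numbers (ring A = C1–C5 and C10, ring B = C5–C10, C11 = the CH2 link to the arene); α is the face of the C5 hydroxyl; systematic names use naphthalene numbering.

## Route

Step 1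
Reactants: 1 bis(phenylsulfonyl)methane; 2 1-bromo-3-methylbut-2-ene (prenyl bromide)
Product: 3 4-methyl-1,1-bis(phenylsulfonyl)pent-3-ene
Conditions: K2CO3 (1.0 equiv), 1 in 1.5-fold excess, DMF, 25 °C
Reagents that add atoms: none
Why: SN2 C-alkylation of the doubly sulfonyl-stabilised carbanion of 1 at the primary allylic carbon of 2, with 1 kept in excess so that the less acidic mono-alkylation product is not alkylated again.

Step 2
Reactants: 3 4-methyl-1,1-bis(phenylsulfonyl)pent-3-ene; 4 phenol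
Product: 5 4-[2-methyl-5,5-bis(phenylsulfonyl)pentan-2-yl]phenol
Conditions: 4 (6 equiv), Amberlyst-15 (sulfonic acid resin), ClCH2CH2Cl, 70 °C
Reagents that add atoms: none
Why: Friedel–Crafts alkylation in which Markovnikov protonation of the trisubstituted alkene gives a tertiary carbocation that substitutes phenol at the para position under thermodynamic control (ortho and O-alkyl adducts revert), the excess phenol suppressing dialkylation.

Step 3
Reactants: 5 4-[2-methyl-5,5-bis(phenylsulfonyl)pentan-2-yl]phenol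
Product: 6 4-hydroxy-4-[2-methyl-5,5-bis(phenylsulfonyl)pentan-2-yl]cyclohexa-2,5-dien-1-one
Conditions: PhI(OAc)2 (1.2 equiv), MeCN/H2O 3:1, 0 °C
Reagents that add atoms: water, O
Why: Hypervalent-iodine oxidative dearomatisation in which the oxidised phenol is captured by water at the substituted para carbon to give the achiral p-quinol, while the weakly acidic medium keeps the C–H-acidic bis-sulfone from cyclising prematurely.

Step 4
Reactants: 6 4-hydroxy-4-[2-methyl-5,5-bis(phenylsulfonyl)pentan-2-yl]cyclohexa-2,5-dien-1-one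
Product: 7 (4aS,8aS)-4a-hydroxy-5,5-dimethyl-8,8-bis(phenylsulfonyl)-4a,5,6,7,8,8a-hexahydronaphthalen-2(1H)-one
Conditions: cinchona-derived thiourea 1-[3,5-bis(trifluoromethyl)phenyl]-3-(9-deoxy-epi-quinidin-9-yl or 9-deoxy-epi-quinin-9-yl)thiourea (10 mol %, using the pseudo-enantiomer that gives (4aS,8aS)-7), toluene, 25 °C
Reagents that add atoms: none
Why: Organocatalytic intramolecular Michael addition that desymmetrises the prochiral cyclohexadienone, the tether reaching the enone β-carbon C10 only from the face on which C4 sits so that the new ring is necessarily cis-fused with 5-OH and 10-H syn, while the bifunctional catalyst (amine base plus hydrogen-bond donor) selects one of the two enantiotopic enone arms and so fixes C5 and C10 absolutely (the sense shown by the first run decides which pseudo-enantiomer is used).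

Step 5
Reactants: 7 (4aS,8aS)-4a-hydroxy-5,5-dimethyl-8,8-bis(phenylsulfonyl)-4a,5,6,7,8,8a-hexahydronaphthalen-2(1H)-one
Product: 8 (4aS,8aS)-5,5-dimethyl-8,8-bis(phenylsulfonyl)-1,2,4a,5,6,7,8,8a-octahydronaphthalene-2,4a-diol (both C2 epimers)
Conditions: NaBH4, CeCl3·7H2O, MeOH, −78 to 0 °C
Reagents that add atoms: none
Why: Luche 1,2-reduction turns the enone into an allylic alcohol (new carbinol configuration irrelevant, reoxidised in step 7), which protects it from the electron-transfer conditions of step 6 and removes any chance of retro-Michael ring opening.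

Step 6
Reactants: 8 (4aS,8aS)-5,5-dimethyl-8,8-bis(phenylsulfonyl)-1,2,4a,5,6,7,8,8a-octahydronaphthalene-2,4a-diol
Product: 10 (4aR,8aS)-5,5-dimethyl-1,2,4a,5,6,7,8,8a-octahydronaphthalene-2,4a-diol (both C2 epimers), via monosulfone diol 9 (not isolated)
Conditions: Mg turnings (30 equiv), MeOH, 25 to 50 °C
Reagents that add atoms: none
Why: Reductive desulfonylation by single-electron transfer from magnesium cleaves the two C–S bonds one after the other and leaves C1 as CH2, the isolated alkene and the alcohols being inert.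

Step 7
Reactants: 10 (4aR,8aS)-5,5-dimethyl-1,2,4a,5,6,7,8,8a-octahydronaphthalene-2,4a-diol
Product: 11 (4aR,8aS)-4a-hydroxy-5,5-dimethyl-4a,5,6,7,8,8a-hexahydronaphthalen-2(1H)-one
Conditions: MnO2 (activated, 15 equiv), CH2Cl2, 25 °C
Reagents that add atoms: none
Why: Chemoselective allylic oxidation in which MnO2 oxidises only the secondary allylic alcohol back to the enone, whose C6=C7 double bond and quaternary C5 confine all later enolisation of the C8 ketone to C9.

Step 8
Reactants: 11 (4aR,8aS)-4a-hydroxy-5,5-dimethyl-4a,5,6,7,8,8a-hexahydronaphthalen-2(1H)-one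
Product: 13 (1S,4aS,8aS)-4a-hydroxy-1,5,5-trimethyl-4a,5,6,7,8,8a-hexahydronaphthalen-2(1H)-one (major C1 epimer), via dilithium enolate 12 (not isolated)
Conditions: LiN(iPr)2 (2.2 equiv), THF, −78 °C; MeI (1.2 equiv), −78 to −40 °C
Reagents that add atoms: iodomethane, CI
Why: Enolate alkylation in which C9 is the only enolisable position, so the cross-conjugated dienolate forms regiospecifically and is C-methylated mainly anti to the ring A carbon on C10, the C9 configuration being erased again in step 12.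

Step 9
Reactants: 14 1,2,4,5-tetramethoxybenzene
Product: 16 2,3,5,6-tetramethoxybenzaldehyde, via aryllithium 15 (not isolated)
Conditions: n-BuLi, TMEDA, THF, 0 °C; DMF, 0 to 25 °C; aqueous work-up
Reagents that add atoms: N,N-dimethylformamide, CN(C)C=O
Why: Directed ortho-lithiation at the position flanked by two methoxy groups followed by Bouveault formylation of the aryllithium with DMF.

Step 10
Reactants: 16 2,3,5,6-tetramethoxybenzaldehyde
Product: 17 2-hydroxy-3,5,6-trimethoxybenzaldehyde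
Conditions: BCl3 (1.05 equiv), CH2Cl2, −78 to 0 °C; H2O
Reagents that add atoms: none
Why: Chelation-controlled Lewis-acid ether cleavage in which BCl3 bound to the aldehyde oxygen removes only a methyl group ortho to the carbonyl (the two ortho positions are equivalent), marking the oxygen that ends as the quinone hydroxyl.

Step 11
Reactants: 17 2-hydroxy-3,5,6-trimethoxybenzaldehyde
Product: 18 2-(benzyloxy)-3,5,6-trimethoxybenzaldehyde
Conditions: BnBr, K2CO3, DMF, 60 °C
Reagents that add atoms: benzyl bromide, BrCc1ccccc1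
Why: Williamson ether synthesis on the phenoxide gives a benzyl ether that survives strong base and brief acid and still stabilises the benzylic cation needed in step 13.

Step 12
Reactants: 13 (1S,4aS,8aS)-4a-hydroxy-1,5,5-trimethyl-4a,5,6,7,8,8a-hexahydronaphthalen-2(1H)-one; 18 2-(benzyloxy)-3,5,6-trimethoxybenzaldehyde
Product: 20 (1R,4aS,8aS)-1-{[2-(benzyloxy)-3,5,6-trimethoxyphenyl](hydroxy)methyl}-4a-hydroxy-1,5,5-trimethyl-4a,5,6,7,8,8a-hexahydronaphthalen-2(1H)-one (both carbinol epimers), via dilithium enolate 19 (not isolated)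
Conditions: LiN(iPr)2 (2.3 equiv), THF, −78 to −30 °C; 18, −78 °C; AcOH quench at −78 °C
Reagents that add atoms: none
Why: Crossed aldol addition, the fragment-uniting key step, in which the regiodefined tetrasubstituted lithium enolate attacks the non-enolisable aldehyde through its α-face, anti to the ring A carbon C1 on the neighbouring C10 and on the side of the C5 lithium alkoxide, so that the quaternary C9 is formed with the aryl-bearing carbon α and the methyl β, the cold acidic quench forestalling retro-aldol cleavage.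

Step 13
Reactants: 20 (1R,4aS,8aS)-1-{[2-(benzyloxy)-3,5,6-trimethoxyphenyl](hydroxy)methyl}-4a-hydroxy-1,5,5-trimethyl-4a,5,6,7,8,8a-hexahydronaphthalen-2(1H)-one
Product: 21 (1S,4aS,8aS)-1-{[2-(benzyloxy)-3,5,6-trimethoxyphenyl]methyl}-4a-hydroxy-1,5,5-trimethyl-4a,5,6,7,8,8a-hexahydronaphthalen-2(1H)-one
Conditions: Et3SiH (5 equiv), CF3CO2H (10 equiv), CH2Cl2, −20 to 0 °C
Reagents that add atoms: none
Why: Ionic hydrogenation in which acid ionises only the benzylic alcohol (cation stabilised by two ortho alkoxy groups) and Et3SiH delivers hydride to it, C9 being quaternary so that no elimination is possible, the tertiary C5–OH being γ to the enone and therefore not ionised, and any transient C5–O–C11 ether re-ionising and being reduced as well.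

Step 14
Reactants: 21 (1S,4aS,8aS)-1-{[2-(benzyloxy)-3,5,6-trimethoxyphenyl]methyl}-4a-hydroxy-1,5,5-trimethyl-4a,5,6,7,8,8a-hexahydronaphthalen-2(1H)-one
Product: 22 (1S,4aS,8aS)-4a-hydroxy-1-[(2-hydroxy-3,5,6-trimethoxyphenyl)methyl]-1,5,5-trimethyloctahydronaphthalen-2(1H)-one
Conditions: H2 (1 atm), Pd/C (10 wt %), EtOAc/EtOH, 25 °C
Reagents that add atoms: none
Why: Heterogeneous catalytic hydrogenation saturates the C6=C7 enone double bond and hydrogenolyses the O-benzyl group in the same operation without touching ketone, arene or tertiary alcohol.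

Step 15
Reactants: 22 (1S,4aS,8aS)-4a-hydroxy-1-[(2-hydroxy-3,5,6-trimethoxyphenyl)methyl]-1,5,5-trimethyloctahydronaphthalen-2(1H)-one
Product: 23 2-{[(1S,4aS,8aS)-4a-hydroxy-1,5,5-trimethyl-2-oxodecahydronaphthalen-1-yl]methyl}-3,4,6-trimethoxyphenyl 4-methylbenzenesulfonate
Conditions: TsCl, Et3N, DMAP (cat.), CH2Cl2, 0 to 25 °C
Reagents that add atoms: 4-methylbenzenesulfonyl chloride, Cc1ccc(cc1)S(Cl)(=O)=O
Why: Sulfonylation of the phenol (the tertiary alcohol is inert) installs an electron-withdrawing group that survives base and cuprate, steers the later oxidation to the other para-dimethoxy pair and finally leaves as a good nucleofuge.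

Step 16
Reactants: 23 2-{[(1S,4aS,8aS)-4a-hydroxy-1,5,5-trimethyl-2-oxodecahydronaphthalen-1-yl]methyl}-3,4,6-trimethoxyphenyl 4-methylbenzenesulfonate
Product: 25 (1S,4aS,8aS)-4a-hydroxy-1,5,5-trimethyl-1-{[3,4,6-trimethoxy-2-(tosyloxy)phenyl]methyl}-1,4,4a,5,6,7,8,8a-octahydronaphthalen-2-yl trifluoromethanesulfonate, via dipotassium enolate 24 (not isolated)
Conditions: KN(SiMe3)2 (2.2 equiv), THF, −78 °C; PhNTf2 (1.1 equiv), −78 to 0 °C
Reagents that add atoms: N-phenylbis(trifluoromethanesulfonimide), FC(F)(F)S(=O)(=O)N(c1ccccc1)S(=O)(=O)C(F)(F)F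
Why: Enol triflate formation in which, C9 being quaternary, the ketone can only be deprotonated at C7, so trapping the potassium enolate with PhNTf2 gives the C7=C8 enol triflate regiospecifically.

Step 17
Reactants: 25 (1S,4aS,8aS)-4a-hydroxy-1,5,5-trimethyl-1-{[3,4,6-trimethoxy-2-(tosyloxy)phenyl]methyl}-1,4,4a,5,6,7,8,8a-octahydronaphthalen-2-yl trifluoromethanesulfonate
Product: 26 2-{[(1S,4aS,8aS)-4a-hydroxy-1,2,5,5-tetramethyl-1,4,4a,5,6,7,8,8a-octahydronaphthalen-1-yl]methyl}-3,4,6-trimethoxyphenyl 4-methylbenzenesulfonate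
Conditions: Me2CuLi (4 equiv), THF, −20 to 0 °C
Reagents that add atoms: lithium dimethylcuprate, [Li+].C[Cu-]C
Why: Cuprate cross-coupling of the alkenyl triflate (McMurry–Scott conditions) replaces OTf by methyl with retention of the double-bond position.

Step 18
Reactants: 26 2-{[(1S,4aS,8aS)-4a-hydroxy-1,2,5,5-tetramethyl-1,4,4a,5,6,7,8,8a-octahydronaphthalen-1-yl]methyl}-3,4,6-trimethoxyphenyl 4-methylbenzenesulfonate
Product: 27 2-{[(1R,2S,4aS,8aS)-4a-hydroxy-1,2,5,5-tetramethyldecahydronaphthalen-1-yl]methyl}-3,4,6-trimethoxyphenyl 4-methylbenzenesulfonate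
Conditions: [Ir(cod)(PCy3)(py)]PF6 (10 mol %), H2 (1 atm), CH2Cl2, 25 °C
Reagents that add atoms: none
Why: Hydroxyl-directed hydrogenation in which the cationic iridium catalyst binds the homoallylic tertiary C5–OH and delivers H2 to the α-face of C7=C8, so that H8 is α and the C8 methyl β (cis to the C9 methyl).

Step 19
Reactants: 27 2-{[(1R,2S,4aS,8aS)-4a-hydroxy-1,2,5,5-tetramethyldecahydronaphthalen-1-yl]methyl}-3,4,6-trimethoxyphenyl 4-methylbenzenesulfonate
Product: 28 2-{[(1R,2S,4aS,8aS)-4a-hydroxy-1,2,5,5-tetramethyldecahydronaphthalen-1-yl]methyl}-4-methoxy-3,6-dioxocyclohexa-1,4-dien-1-yl 4-methylbenzenesulfonate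
Conditions: (NH4)2Ce(NO3)6 (2.5 equiv), MeCN/H2O 2:1, 0 °C
Reagents that add atoms: water, O
Why: Oxidative demethylation by tetravalent cerium in which the arene radical cation is attacked by water at the only para-dimethoxy pair (the other para pair carries the deactivating sulfonate), giving the p-quinone with the sulfonyloxy group next to the alkyl branch and the remaining methoxy next to H.

Step 20
Reactants: 28 2-{[(1R,2S,4aS,8aS)-4a-hydroxy-1,2,5,5-tetramethyldecahydronaphthalen-1-yl]methyl}-4-methoxy-3,6-dioxocyclohexa-1,4-dien-1-yl 4-methylbenzenesulfonate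
Product: 29 2-hydroxy-3-{[(1R,2S,4aS,8aS)-4a-hydroxy-1,2,5,5-tetramethyldecahydronaphthalen-1-yl]methyl}-5-methoxycyclohexa-2,5-diene-1,4-dione (target)
Conditions: K2CO3, THF/H2O 1:1, 0 to 25 °C; then 1 M HCl to pH 3 at 0 °C
Reagents that add atoms: water, O
Why: Addition–elimination at the quinone (vinylogous acyl substitution) in which hydroxide displaces the far better leaving group, sulfonate, only at the carbon next to the alkyl branch, the resulting hydroxyquinone anion being inert to further substitution so that the 2-hydroxy-5-methoxy pattern is fixed.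

## Compound list

1 | bis(phenylsulfonyl)methane | O=S(=O)(CS(=O)(=O)c1ccccc1)c1ccccc1 | starting material
2 | 1-bromo-3-methylbut-2-ene (prenyl bromide) | CC(C)=CCBr | starting material
3 | 4-methyl-1,1-bis(phenylsulfonyl)pent-3-ene | CC(C)=CCC(S(=O)(=O)c1ccccc1)S(=O)(=O)c1ccccc1 | intermediate
4 | phenol | Oc1ccccc1 | starting material
5 | 4-[2-methyl-5,5-bis(phenylsulfonyl)pentan-2-yl]phenol | CC(C)(CCC(S(=O)(=O)c1ccccc1)S(=O)(=O)c1ccccc1)c1ccc(O)cc1 | intermediate
6 | 4-hydroxy-4-[2-methyl-5,5-bis(phenylsulfonyl)pentan-2-yl]cyclohexa-2,5-dien-1-one (achiral p-quinol) | O=C1C=CC(O)(C=C1)C(C)(C)CCC(S(=O)(=O)c1ccccc1)S(=O)(=O)c1ccccc1 | intermediate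
7 | (4aS,8aS)-4a-hydroxy-5,5-dimethyl-8,8-bis(phenylsulfonyl)-4a,5,6,7,8,8a-hexahydronaphthalen-2(1H)-one (cis-fused, OH and 8a-H on the same face) | O=C1C=C[C@]2(O)[C@H](C1)C(S(=O)(=O)c1ccccc1)(S(=O)(=O)c1ccccc1)CCC2(C)C | intermediate
8 | (4aS,8aS)-5,5-dimethyl-8,8-bis(phenylsulfonyl)-1,2,4a,5,6,7,8,8a-octahydronaphthalene-2,4a-diol (both C2 epimers) | OC1C=C[C@]2(O)[C@H](C1)C(S(=O)(=O)c1ccccc1)(S(=O)(=O)c1ccccc1)CCC2(C)C | intermediate
9 | (4aS,8aS)-5,5-dimethyl-8-(phenylsulfonyl)-1,2,4a,5,6,7,8,8a-octahydronaphthalene-2,4a-diol (C2 and C8 epimers) | OC1C=C[C@]2(O)[C@H](C1)C(S(=O)(=O)c1ccccc1)CCC2(C)C | intermediate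
10 | (4aR,8aS)-5,5-dimethyl-1,2,4a,5,6,7,8,8a-octahydronaphthalene-2,4a-diol (both C2 epimers) | OC1C=C[C@]2(O)[C@H](C1)CCCC2(C)C | intermediate
11 | (4aR,8aS)-4a-hydroxy-5,5-dimethyl-4a,5,6,7,8,8a-hexahydronaphthalen-2(1H)-one | O=C1C=C[C@]2(O)[C@H](C1)CCCC2(C)C | intermediate
12 | dilithium salt of 11 (C5 alkoxide and C8=C9 enolate) | C2=C(O[Li])C=C[C@]3(O[Li])[C@H]2CCCC3(C)C | intermediate
13 | (1S,4aS,8aS)-4a-hydroxy-1,5,5-trimethyl-4a,5,6,7,8,8a-hexahydronaphthalen-2(1H)-one (major C1 epimer, methyl anti to ring A) | C[C@@H]2C(=O)C=C[C@]3(O)[C@H]2CCCC3(C)C | intermediate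
14 | 1,2,4,5-tetramethoxybenzene | COc1cc(OC)c(OC)cc1OC | starting material
15 | (2,3,5,6-tetramethoxyphenyl)lithium | [Li]c1c(OC)c(OC)cc(OC)c1OC | intermediate
16 | 2,3,5,6-tetramethoxybenzaldehyde | O=Cc1c(OC)c(OC)cc(OC)c1OC | intermediate
17 | 2-hydroxy-3,5,6-trimethoxybenzaldehyde | O=Cc1c(O)c(OC)cc(OC)c1OC | intermediate
18 | 2-(benzyloxy)-3,5,6-trimethoxybenzaldehyde | O=Cc1c(OCc2ccccc2)c(OC)cc(OC)c1OC | intermediate
19 | dilithium salt of 13 (C5 alkoxide and C8=C9 enolate) | CC2=C(O[Li])C=C[C@]3(O[Li])[C@H]2CCCC3(C)C | intermediate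
20 | (1R,4aS,8aS)-1-{[2-(benzyloxy)-3,5,6-trimethoxyphenyl](hydroxy)methyl}-4a-hydroxy-1,5,5-trimethyl-4a,5,6,7,8,8a-hexahydronaphthalen-2(1H)-one (both carbinol epimers) | COc1cc(OC)c(OC)c(C(O)[C@]2(C)C(=O)C=C[C@]3(O)[C@H]2CCCC3(C)C)c1OCc1ccccc1 | intermediate
21 | (1S,4aS,8aS)-1-{[2-(benzyloxy)-3,5,6-trimethoxyphenyl]methyl}-4a-hydroxy-1,5,5-trimethyl-4a,5,6,7,8,8a-hexahydronaphthalen-2(1H)-one | COc1cc(OC)c(OC)c(C[C@]2(C)C(=O)C=C[C@]3(O)[C@H]2CCCC3(C)C)c1OCc1ccccc1 | intermediate
22 | (1S,4aS,8aS)-4a-hydroxy-1-[(2-hydroxy-3,5,6-trimethoxyphenyl)methyl]-1,5,5-trimethyloctahydronaphthalen-2(1H)-one | COc1cc(OC)c(OC)c(C[C@]2(C)C(=O)CC[C@]3(O)[C@H]2CCCC3(C)C)c1O | intermediate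
23 | 2-{[(1S,4aS,8aS)-4a-hydroxy-1,5,5-trimethyl-2-oxodecahydronaphthalen-1-yl]methyl}-3,4,6-trimethoxyphenyl 4-methylbenzenesulfonate | COc1cc(OC)c(OC)c(C[C@]2(C)C(=O)CC[C@]3(O)[C@H]2CCCC3(C)C)c1OS(=O)(=O)c1ccc(C)cc1 | intermediate
24 | dipotassium salt of 23 (C5 alkoxide and C7=C8 enolate) | COc1cc(OC)c(OC)c(C[C@]2(C)C(O[K])=CC[C@]3(O[K])[C@H]2CCCC3(C)C)c1OS(=O)(=O)c1ccc(C)cc1 | intermediate
25 | (1S,4aS,8aS)-4a-hydroxy-1,5,5-trimethyl-1-{[3,4,6-trimethoxy-2-(tosyloxy)phenyl]methyl}-1,4,4a,5,6,7,8,8a-octahydronaphthalen-2-yl trifluoromethanesulfonate | COc1cc(OC)c(OC)c(C[C@]2(C)C(OS(=O)(=O)C(F)(F)F)=CC[C@]3(O)[C@H]2CCCC3(C)C)c1OS(=O)(=O)c1ccc(C)cc1 | intermediate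
26 | 2-{[(1S,4aS,8aS)-4a-hydroxy-1,2,5,5-tetramethyl-1,4,4a,5,6,7,8,8a-octahydronaphthalen-1-yl]methyl}-3,4,6-trimethoxyphenyl 4-methylbenzenesulfonate | COc1cc(OC)c(OC)c(C[C@]2(C)C(C)=CC[C@]3(O)[C@H]2CCCC3(C)C)c1OS(=O)(=O)c1ccc(C)cc1 | intermediate
27 | 2-{[(1R,2S,4aS,8aS)-4a-hydroxy-1,2,5,5-tetramethyldecahydronaphthalen-1-yl]methyl}-3,4,6-trimethoxyphenyl 4-methylbenzenesulfonate | COc1cc(OC)c(OC)c(C[C@]2(C)[C@@H](C)CC[C@]3(O)[C@H]2CCCC3(C)C)c1OS(=O)(=O)c1ccc(C)cc1 | intermediate
28 | 2-{[(1R,2S,4aS,8aS)-4a-hydroxy-1,2,5,5-tetramethyldecahydronaphthalen-1-yl]methyl}-4-methoxy-3,6-dioxocyclohexa-1,4-dien-1-yl 4-methylbenzenesulfonate | COC1=CC(=O)C(OS(=O)(=O)c2ccc(C)cc2)=C(C[C@]2(C)[C@@H](C)CC[C@]3(O)[C@H]2CCCC3(C)C)C1=O | intermediate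
29 | 2-hydroxy-3-{[(1R,2S,4aS,8aS)-4a-hydroxy-1,2,5,5-tetramethyldecahydronaphthalen-1-yl]methyl}-5-methoxycyclohexa-2,5-diene-1,4-dione | COC1=CC(=O)C(O)=C(C[C@]2(C)[C@@H](C)CC[C@]3(O)[C@H]2CCCC3(C)C)C1=O | target

## Step count and weak points

Total step count: 20. Longest linear sequence: 17 steps (steps 1–8 and 12–20); the aryl branch (steps 9–11) joins at step 12.

Three steps most likely to fail:

Step 3 (oxidative dearomatisation of a phenol with a bulky tertiary para substituent; ipso-dealkylation or ortho attack may compete). The fallback sets out from 1 and returns at 6, building the quinol by 1,2-addition to a quinone monoketal instead. Commercial 4,4-dimethoxycyclohexa-2,5-dien-1-one F1 is treated with prenylmagnesium chloride (Me2C=CHCH2MgCl, THF, −78 °C), which adds through its γ-carbon to give 4,4-dimethoxy-1-(2-methylbut-3-en-2-yl)cyclohexa-2,5-dien-1-ol F2. The tertiary alcohol is silylated with N-trimethylsilylimidazole to give {[4,4-dimethoxy-1-(2-methylbut-3-en-2-yl)cyclohexa-2,5-dien-1-yl]oxy}trimethylsilane F3. 9-BBN followed by NaBO3·4H2O hydroborates only the terminal vinyl group to give 3-[4,4-dimethoxy-1-(trimethylsilyloxy)cyclohexa-2,5-dien-1-yl]-3-methylbutan-1-ol F4. I2, PPh3 and imidazole convert this into {[1-(4-iodo-2-methylbutan-2-yl)-4,4-dimethoxycyclohexa-2,5-dien-1-yl]oxy}trimethylsilane F5. The sodium salt of 1 (NaH, DMF, 60 °C) displaces iodide to give {[4,4-dimethoxy-1-(2-methyl-5,5-bis(phenylsulfonyl)pentan-2-yl)cyclohexa-2,5-dien-1-yl]oxy}trimethylsilane F6, and 1 M HCl in THF cleaves ketal and silyl ether to give 6.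

Step 4 (enantioselectivity of the desymmetrising Michael addition with a free tertiary OH and a gem-dimethyl tether). The fallback sets out from 6 and returns at 7, replacing asymmetric catalysis by resolution. Compound 6 is cyclised with an achiral base (Cs2CO3, MeCN, 25 °C) to the racemate, that is 7 together with its mirror image (4aR,8aR)-4a-hydroxy-5,5-dimethyl-8,8-bis(phenylsulfonyl)-4a,5,6,7,8,8a-hexahydronaphthalen-2(1H)-one F7. The two are separated by preparative chromatography on a chiral stationary phase (amylose tris(3,5-dimethylphenylcarbamate)), and F7 is discarded.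

Step 12 (aldol addition of a hindered tetrasubstituted enolate to a di-ortho-substituted aldehyde; slow addition or retro-aldol). The fallback sets out from 18 and 13 and returns at 21, replacing the aldol and deoxygenation by a direct enolate benzylation. Aldehyde 18 is reduced with NaBH4 (MeOH, 0 °C) to [2-(benzyloxy)-3,5,6-trimethoxyphenyl]methanol F8, which PBr3 (Et2O, 0 °C) converts into 2-(benzyloxy)-1-(bromomethyl)-3,5,6-trimethoxybenzene F9. The dilithium enolate 19 (from 13, LiN(iPr)2, THF/DMPU, −78 to 0 °C) is alkylated by F9 in an SN2 reaction from the same α-face, which gives 21 directly, so step 13 is bypassed.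

Further compounds
F1 | step 3 | 4,4-dimethoxycyclohexa-2,5-dien-1-one | COC1(OC)C=CC(=O)C=C1
F2 | step 3 | 4,4-dimethoxy-1-(2-methylbut-3-en-2-yl)cyclohexa-2,5-dien-1-ol | COC1(OC)C=CC(O)(C=C1)C(C)(C)C=C
F3 | step 3 | {[4,4-dimethoxy-1-(2-methylbut-3-en-2-yl)cyclohexa-2,5-dien-1-yl]oxy}trimethylsilane | COC1(OC)C=CC(O[Si](C)(C)C)(C=C1)C(C)(C)C=C
F4 | step 3 | 3-[4,4-dimethoxy-1-(trimethylsilyloxy)cyclohexa-2,5-dien-1-yl]-3-methylbutan-1-ol | COC1(OC)C=CC(O[Si](C)(C)C)(C=C1)C(C)(C)CCO
F5 | step 3 | {[1-(4-iodo-2-methylbutan-2-yl)-4,4-dimethoxycyclohexa-2,5-dien-1-yl]oxy}trimethylsilane | COC1(OC)C=CC(O[Si](C)(C)C)(C=C1)C(C)(C)CCI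
F6 | step 3 | {[4,4-dimethoxy-1-(2-methyl-5,5-bis(phenylsulfonyl)pentan-2-yl)cyclohexa-2,5-dien-1-yl]oxy}trimethylsilane | COC1(OC)C=CC(O[Si](C)(C)C)(C=C1)C(C)(C)CCC(S(=O)(=O)c1ccccc1)S(=O)(=O)c1ccccc1
F7 | step 4 | (4aR,8aR)-4a-hydroxy-5,5-dimethyl-8,8-bis(phenylsulfonyl)-4a,5,6,7,8,8a-hexahydronaphthalen-2(1H)-one | O=C1C=C[C@@]2(O)[C@@H](C1)C(S(=O)(=O)c1ccccc1)(S(=O)(=O)c1ccccc1)CCC2(C)C
F8 | step 12 | [2-(benzyloxy)-3,5,6-trimethoxyphenyl]methanol | OCc1c(OCc2ccccc2)c(OC)cc(OC)c1OC
F9 | step 12 | 2-(benzyloxy)-1-(bromomethyl)-3,5,6-trimethoxybenzene | BrCc1c(OCc2ccccc2)c(OC)cc(OC)c1OC
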